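**Retrosynthetic overview**
1. Triene last: the C8'–C9' sp2–sp2 bond comes from a Suzuki–Miyaura coupling of dioxolane alkenylboronate 13 with (1E,4Z)-dienyl iodide 16; 13 comes from terminal alkene 12 by cross-metathesis.
2. Acetate arm of 12: silyl ketene acetal addition to the peroxycarbenium ion of 3-methoxy-1,2-dioxolane 10 (sets C3 under substrate control).
3. Key disconnection: both ring C–O bonds (O–C5, then O–C3) in one operation, by enantioselective conjugate addition of H2O2 to (E)-β,β-dialkyl enone 7 and hemiketal closure; this is the only ring, formed here (sets C5).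
4. Enone 7: syn-carbocupration of methyl but-2-ynoate with oct-7-enylcopper, then Weinreb ketone synthesis.
5. Iodide 16: (Z)-hex-3-en-1-ol, oxidation, Takai olefination.

Assumption: the sense of induction in step 3 is taken as (5S) with the quinidine-derived amine; if a model run shows the opposite, the quinine-derived pseudoenantiomer is used and nothing else changes.

**Step 1**
Reactants: 1 8-bromooct-1-ene; 2 methyl but-2-ynoate
Product: 5 methyl (2E)-3-methylundeca-2,10-dienoate, via oct-7-en-1-ylmagnesium bromide 3 (not isolated), via oct-7-en-1-ylcopper 4 (not isolated)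
Conditions: Mg, THF, rt; CuBr·SMe2, THF, −40 °C; then 2, −78 °C; MeOH quench at −78 °C
Reagents that add atoms: none
Why: Normant-type syn-carbocupration of an ynoate puts the alkyl group and copper on the same face, so protonation with retention gives the (E)-enoate whose geometry later decides which enone face maps onto (5S).

**Step 2**
Reactants: 5 methyl (2E)-3-methylundeca-2,10-dienoate
Product: 7 (3E)-4-methyldodeca-3,11-dien-2-one, via Weinreb amide 6 (not isolated)
Conditions: MeNH(OMe)·HCl (1.5 equiv), iPrMgCl (3.0 equiv), THF, −20 °C; then MeMgBr (2 equiv), 0 °C; 1 M HCl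
Reagents that add atoms: methylmagnesium bromide (C[Mg]Br)
Why: One-pot Weinreb ketone synthesis, in which the chloromagnesium amide turns the ester into the N-methoxy-N-methylamide and its chelated adduct with MeMgBr stops at the ketone, leaving the alkene geometry untouched.

**Step 3**
Reactants: 7 (3E)-4-methyldodeca-3,11-dien-2-one
Product: 9 (5S)-3,5-dimethyl-5-(oct-7-en-1-yl)-1,2-dioxolan-3-ol (both C3 epimers), via hydroperoxy ketone 8 (not isolated)
Conditions: 50% aq. H2O2 (3 equiv), 9-amino-9-deoxy-epi-quinidine (10 mol%), CF3CO2H (20 mol%), 1,4-dioxane, 30 °C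
Reagents that add atoms: hydrogen peroxide (OO)
Why: Proposed new method: a primary-amine-salt (iminium) catalysed enantioselective conjugate addition of H2O2 to an acyclic (E)-β,β-dialkyl enone, creating a fully substituted C–OO stereocentre; the cinchona primary amine condenses with the hindered ketone, its protonated quinuclidine hydrogen-bonds H2O2 and delivers it to one face of the iminium β-carbon, and because the E geometry fixes where methyl and octenyl sit, face selection alone sets (5S); hydrolysis releases hydroperoxy ketone 8, whose OOH closes on the ketone (second C–O bond) to form the ring, which removes the product from retro-addition and Weitz–Scheffer epoxide closure; the closest known reaction types are the cinchona-primary-amine-catalysed hydroperoxidation of β-monosubstituted acyclic enones to 1,2-dioxolan-3-ols, the related epoxidation of 3-substituted cyclohexenones, and the racemic addition of H2O2 to mesityl oxide.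

**Step 4**
Reactants: 9 (5S)-3,5-dimethyl-5-(oct-7-en-1-yl)-1,2-dioxolan-3-ol
Product: 10 (5S)-3-methoxy-3,5-dimethyl-5-(oct-7-en-1-yl)-1,2-dioxolane (both C3 epimers)
Conditions: MeOH, TsOH·H2O (5 mol%), rt
Reagents that add atoms: methanol (CO)
Why: Acid-catalysed ketalisation of the peroxyhemiketal exchanges OH for OMe without touching C5, and the C3 mixture is irrelevant because C3 becomes planar in step 5.

**Step 5**
Reactants: 10 (5S)-3-methoxy-3,5-dimethyl-5-(oct-7-en-1-yl)-1,2-dioxolane
Product: 12 methyl 2-[(3R,5S)-3,5-dimethyl-5-(oct-7-en-1-yl)-1,2-dioxolan-3-yl]acetate, via peroxycarbenium ion 11 (not isolated)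
Conditions: CH2=C(OMe)OTBS (2.5 equiv), TMSOTf (0.2 equiv), CH2Cl2, −78 °C
Reagents that add atoms: 1-(tert-butyldimethylsilyloxy)-1-methoxyethene (C=C(OC)O[Si](C)(C)C(C)(C)C)
Why: Mukaiyama-type substitution of a 3-alkoxy-1,2-dioxolane, in which the silyl ketene acetal attacks peroxycarbenium ion 11 anti to the larger (octenyl) C5 substituent and sets (3R) with only modest substrate control (about 2:1 expected), the (3S,5S) epimer being removed by chromatography.

**Step 6**
Reactants: 12 methyl 2-[(3R,5S)-3,5-dimethyl-5-(oct-7-en-1-yl)-1,2-dioxolan-3-yl]acetate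
Product: 13 methyl 2-[(3R,5S)-3,5-dimethyl-5-[(7E)-8-(4,4,5,5-tetramethyl-1,3,2-dioxaborolan-2-yl)oct-7-en-1-yl]-1,2-dioxolan-3-yl]acetate
Conditions: vinyl–Bpin (3 equiv), second-generation Grubbs catalyst RuCl2(=CHPh)(H2IMes)(PCy3) (5 mol%), CH2Cl2, 40 °C
Reagents that add atoms: 2-ethenyl-4,4,5,5-tetramethyl-1,3,2-dioxaborolane (C=CB1OC(C)(C)C(C)(C)O1)
Why: Olefin cross-metathesis of the terminal alkene with vinyl–Bpin gives the (E)-alkenylboronate under thermodynamic control, and hindered dialkyl peroxides and esters are inert to the ruthenium carbene.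

**Step 7**
Reactants: 14 (3Z)-hex-3-en-1-ol
Product: 15 (3Z)-hex-3-enal
Conditions: Dess–Martin periodinane (1.2 equiv), CH2Cl2, 0 °C to rt; used crude at once
Reagents that add atoms: none
Why: Dess–Martin oxidation is fast and non-basic, so the β,γ-unsaturated aldehyde is obtained without migration of the Z-alkene into conjugation.

**Step 8**
Reactants: 15 (3Z)-hex-3-enal
Product: 16 (1E,4Z)-1-iodohepta-1,4-diene
Conditions: CrCl2 (6 equiv), CHI3 (2 equiv), THF/1,4-dioxane 1:6, 0 °C to rt
Reagents that add atoms: iodoform (IC(I)I)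
Why: Takai iodo-olefination through the gem-dichromium carbenoid is E-selective for aliphatic aldehydes and leaves the skipped Z-alkene untouched.

**Step 9**
Reactants: 13 methyl 2-[(3R,5S)-3,5-dimethyl-5-[(7E)-8-(4,4,5,5-tetramethyl-1,3,2-dioxaborolan-2-yl)oct-7-en-1-yl]-1,2-dioxolan-3-yl]acetate; 16 (1E,4Z)-1-iodohepta-1,4-diene
Product: 17 methyl 2-[(3R,5S)-3,5-dimethyl-5-[(7E,9E,12Z)-pentadeca-7,9,12-trien-1-yl]-1,2-dioxolan-3-yl]acetate
Conditions: PdCl2(dppf) (5 mol%), aq. K3PO4 (3 equiv), THF, 25 °C, degassed, dark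
Reagents that add atoms: none
Why: Suzuki–Miyaura coupling of an alkenylboronate with an alkenyl iodide proceeds with retention at both sp2 carbons under mild aqueous phosphate, which a di-tertiary dialkyl peroxide and the β-peroxy ester should survive, and gives the (7E,9E,12Z)-triene.

**Compound list**
1 | 8-bromooct-1-ene | C=CCCCCCCBr | starting material
2 | methyl but-2-ynoate | CC#CC(=O)OC | starting material
3 | oct-7-en-1-ylmagnesium bromide | C=CCCCCCC[Mg]Br | intermediate
4 | oct-7-en-1-ylcopper | C=CCCCCCC[Cu] | intermediate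
5 | methyl (2E)-3-methylundeca-2,10-dienoate | COC(=O)/C=C(\C)CCCCCCC=C | intermediate
6 | (2E)-N-methoxy-N,3-dimethylundeca-2,10-dienamide (Weinreb amide) | CON(C)C(=O)/C=C(\C)CCCCCCC=C | intermediate
7 | (3E)-4-methyldodeca-3,11-dien-2-one | CC(=O)/C=C(\C)CCCCCCC=C | intermediate
8 | (4S)-4-hydroperoxy-4-methyldodec-11-en-2-one | C=CCCCCCC[C@](C)(OO)CC(C)=O | intermediate
9 | (5S)-3,5-dimethyl-5-(oct-7-en-1-yl)-1,2-dioxolan-3-ol (both C3 epimers) | C=CCCCCCC[C@@]1(C)CC(C)(O)OO1 | intermediate
10 | (5S)-3-methoxy-3,5-dimethyl-5-(oct-7-en-1-yl)-1,2-dioxolane (both C3 epimers) | C=CCCCCCC[C@@]1(C)CC(C)(OC)OO1 | intermediate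
11 | (5S)-3,5-dimethyl-5-(oct-7-en-1-yl)-1,2-dioxolan-3-ylium (peroxycarbenium ion) | C=CCCCCCC[C@@]1(C)CC(C)=[O+]O1 | intermediate
12 | methyl 2-[(3R,5S)-3,5-dimethyl-5-(oct-7-en-1-yl)-1,2-dioxolan-3-yl]acetate | C=CCCCCCC[C@@]1(C)C[C@](C)(CC(=O)OC)OO1 | intermediate
13 | methyl 2-[(3R,5S)-3,5-dimethyl-5-[(7E)-8-(4,4,5,5-tetramethyl-1,3,2-dioxaborolan-2-yl)oct-7-en-1-yl]-1,2-dioxolan-3-yl]acetate | CC1(C)OB(/C=C/CCCCCC[C@@]2(C)C[C@](C)(CC(=O)OC)OO2)OC1(C)C | intermediate
14 | (3Z)-hex-3-en-1-ol | CC/C=C\CCO | starting material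
15 | (3Z)-hex-3-enal | CC/C=C\CC=O | intermediate
16 | (1E,4Z)-1-iodohepta-1,4-diene | I/C=C/C/C=C\CC | intermediate
17 | methyl 2-[(3R,5S)-3,5-dimethyl-5-[(7E,9E,12Z)-pentadeca-7,9,12-trien-1-yl]-1,2-dioxolan-3-yl]acetate | CC/C=C\C/C=C/C=C/CCCCCC[C@@]1(C)C[C@](C)(CC(=O)OC)OO1 | target

**Totals**
Total step count: 9. Longest linear sequence: 7 (steps 1 to 6, then 9).

**Three steps most likely to fail**

Step 3 (the proposed new hydroperoxidation). The risks are slow iminium formation with a β,β-disubstituted enone, loss of ee if the iminium equilibrates with its dienamine and scrambles the E/Z geometry, and partial epoxide formation. The fallback uses known chemistry, sets out from 7 and comes back at 12. Enone 7 is treated with aqueous H2O2 under the mild, near-neutral conditions long used to turn mesityl oxide into its 1,2-dioxolan-3-ol. This gives 9 as a racemate, that is 9 mixed 1:1 with (5R)-3,5-dimethyl-5-(oct-7-en-1-yl)-1,2-dioxolan-3-ol F1. Steps 4 and 5 are run unchanged on the racemate and give, beside 10 and 12, (5R)-3-methoxy-3,5-dimethyl-5-(oct-7-en-1-yl)-1,2-dioxolane F2 and methyl 2-[(3S,5R)-3,5-dimethyl-5-(oct-7-en-1-yl)-1,2-dioxolan-3-yl]acetate F3. Preparative chromatography on a chiral stationary phase separates F3 from 12, and the route continues from 12.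

Step 5. The methyl and octenyl groups at C5 differ little in size, so the C3 selectivity may be close to 1:1, and the tertiary peroxycarbenium ion can fragment. The fallback replaces substrate control by reagent control, sets out from 10 and comes back at 12. (4S)-3-Acetyl-4-(propan-2-yl)-1,3-thiazolidine-2-thione is enolised with TiCl4 and iPr2NEt and added at −78 °C to 10 activated with SnCl4, so that the chiral enolate chooses the face of the cation (the auxiliary enantiomer found to be matched is used). This gives 2-[(3R,5S)-3,5-dimethyl-5-(oct-7-en-1-yl)-1,2-dioxolan-3-yl]-1-[(4S)-4-(propan-2-yl)-2-sulfanylidene-1,3-thiazolidin-3-yl]ethan-1-one F4. Methanolysis (MeOH, imidazole, rt) removes the auxiliary and gives 12.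

Step 9 (with step 6). The O–O bond or the base-sensitive β-peroxy ester may not survive ruthenium, palladium and aqueous phosphate, and any (1Z)-iodide in 16 would carry through. The fallback builds the triene before any peroxide exists, sets out from 7 and comes back at 17. Cross-metathesis of 7 with vinyl–Bpin gives (3E,11E)-4-methyl-12-(4,4,5,5-tetramethyl-1,3,2-dioxaborolan-2-yl)dodeca-3,11-dien-2-one F5. Suzuki–Miyaura coupling of F5 with 16 gives (3E,11E,13E,16Z)-4-methylnonadeca-3,11,13,16-tetraen-2-one F6. The conditions of step 3 turn F6 into (5S)-3,5-dimethyl-5-[(7E,9E,12Z)-pentadeca-7,9,12-trien-1-yl]-1,2-dioxolan-3-ol F7, and those of step 4 give (5S)-3-methoxy-3,5-dimethyl-5-[(7E,9E,12Z)-pentadeca-7,9,12-trien-1-yl]-1,2-dioxolane F8. The conditions of step 5 applied to F8 give 17 directly; here the triene has to tolerate H2O2 and the silyl triflate instead.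

**Further compounds**
F1 | step 3 | (5R)-3,5-dimethyl-5-(oct-7-en-1-yl)-1,2-dioxolan-3-ol (both C3 epimers) | C=CCCCCCC[C@]1(C)CC(C)(O)OO1
F2 | step 3 | (5R)-3-methoxy-3,5-dimethyl-5-(oct-7-en-1-yl)-1,2-dioxolane (both C3 epimers) | C=CCCCCCC[C@]1(C)CC(C)(OC)OO1
F3 | step 3 | methyl 2-[(3S,5R)-3,5-dimethyl-5-(oct-7-en-1-yl)-1,2-dioxolan-3-yl]acetate | C=CCCCCCC[C@]1(C)C[C@@](C)(CC(=O)OC)OO1
F4 | step 5 | 2-[(3R,5S)-3,5-dimethyl-5-(oct-7-en-1-yl)-1,2-dioxolan-3-yl]-1-[(4S)-4-(propan-2-yl)-2-sulfanylidene-1,3-thiazolidin-3-yl]ethan-1-one | C=CCCCCCC[C@@]1(C)C[C@](C)(CC(=O)N2[C@@H](C(C)C)CSC2=S)OO1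
F5 | step 9 | (3E,11E)-4-methyl-12-(4,4,5,5-tetramethyl-1,3,2-dioxaborolan-2-yl)dodeca-3,11-dien-2-one | CC(=O)/C=C(\C)CCCCCC/C=C/B1OC(C)(C)C(C)(C)O1
F6 | step 9 | (3E,11E,13E,16Z)-4-methylnonadeca-3,11,13,16-tetraen-2-one | CC(=O)/C=C(\C)CCCCCC/C=C/C=C/C/C=C\CC
F7 | step 9 | (5S)-3,5-dimethyl-5-[(7E,9E,12Z)-pentadeca-7,9,12-trien-1-yl]-1,2-dioxolan-3-ol (both C3 epimers) | CC/C=C\C/C=C/C=C/CCCCCC[C@@]1(C)CC(C)(O)OO1
F8 | step 9 | (5S)-3-methoxy-3,5-dimethyl-5-[(7E,9E,12Z)-pentadeca-7,9,12-trien-1-yl]-1,2-dioxolane (both C3 epimers) | CC/C=C\C/C=C/C=C/CCCCCC[C@@]1(C)CC(C)(OC)OO1
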